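## Analysis of the target

Atom labels used throughout: ring A is the 3,4,5-trimethoxyphenyl ring (C1 to C6); C7 is the ketone carbon, C8 the stereocentre and C9 its methyl group; ring B is the phenoxy ring (C1' to C6') with the ether oxygen on C4', methoxy groups on C3' and C5', and the propenyl group on C1'.

The target 18 is an open-chain 8-O-4' neolignan ketone in which rings A and B are joined only through the link C7(=O)–C8(H)(C9H3)–O–C4'. It has one stereocentre, C8, of (S) configuration, and one stereogenic alkene, the (E)-propenyl group on C1'; the two are remote and independent. C8 is the fragile point: its hydrogen is alpha to an aryl ketone and geminal to an aryloxy group, so any base able to enolise C7/C8 racemises it. The propenyl group becomes an electron-rich styrene once ring B is aromatic, and is then open to acid, electrophiles, one-electron oxidants and radicals, with possible loss of the (E) geometry. The hard bond is the C8–O–C4' ether: a secondary alkyl aryl ether whose oxygen is flanked by two ortho methoxy groups and whose alkyl carbon is both hindered and configurationally labile. The strategy rests on the 1,2,3-trioxygenation of ring B, in which the unit C3'–C4'–C5' is the bis-enol-ether form of a 1,3-diketone whose carbon 2 is C4'. The crowded ether can therefore be made at a carbon flanked by two carbonyl groups before ring B is aromatic, with C1' as the sp3 carbon 5 of that diketone.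

## Retrosynthetic reasoning

**18 to 17.** The two O–CH3 bonds on C3' and C5' are cut first, giving bis-phenol 17. These are cut, and not the ring A methoxy groups, because ring A arrives intact from bromoarene 5 while the two ring B oxygens are the ones that will have been carbonyl oxygens. The forward step has to methylate two phenolic hydroxyls without a base that could enolise C7/C8.

**17 to 16.** Ring B is taken down one oxidation level to the six-membered 1,3-diketone 16. C4' becomes carbon 2, C3' and C5' become the carbonyl carbons, and C1' becomes the sp3 carbon 5 that carries the propenyl group. As an arene, ring B can receive its C4'–O bond only by substitution chemistry that the two ortho substituents and the labile C8 make unattractive; as a diketone, carbon 2 can be a carbene centre. The forward reaction is a dehydrogenation that must act on the ring alone and leave C8 and the side-chain alkene untouched.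

**16 to 8 and 15.** The bond between the ether oxygen and carbon 2 of the diketone (the future O–C4' bond) is cut, giving hydroxy ketone 8 and diazo diketone 15. The C8–O bond is deliberately not cut: forming it would need an SN2 displacement at C8 next to a ketone, with inversion, elimination and enolisation all in play. Cutting O–C4' leaves all four bonds at C8 as they are in 8 and unites two fragments of similar size under neutral conditions. The forward step is a carbenoid O–H insertion that must be chemoselective for the hydroxyl group.

**8 to 7, then to 4 and 6.** The C7–C1 bond is cut, giving the acyl donor 4 (an amide with the hydroxyl masked as a silyl ether) and the aryl Grignard reagent 6, made from bromoarene 5. This places C8 in a fragment that comes from the chiral pool. The forward addition must stop at the ketone and must not deprotonate C8; unmasking of 7 to 8 must be non-basic.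

**4 to 3, then to 1 and 2.** The O–Si bond and then the amide C–N bond are cut, leading to ester 1 and amine 2. Ester 1 already has the (S) configuration and the full C7–C8–C9 unit with its oxygen.

**15 to 14.** The carbon–nitrogen double bond at carbon 2 is cut; diazo transfer onto the acidic methylene of diketone 14 puts it in.

**14 to 9 and 10.** Two ring bonds of 14 are cut: C4–C5, formed by conjugate addition of diester 10 to C4 of dienone 9, and C2–C3, formed by Claisen ring closure of the methyl ketone onto one ester group. The second ester group is removed by decarboxylation. Both partners are commodity chemicals and the (E)-propenyl group is already in 9.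

## Alternatives that were turned down

**Alternative 1:** The C8–O4' bond is disconnected homolytically, so that both halves come from one phenol. Forward, two molecules of (E)-2,6-dimethoxy-4-(prop-1-enyl)phenol A1 are oxidised by a one-electron metal oxidant in an aqueous organic solvent. The phenoxy oxygen of one radical derived from phenol A1 bonds to C8 of the other, and the resulting quinone methide is quenched at C7 by the aqueous medium. This gives 1-(4-hydroxy-3,5-dimethoxyphenyl)-2-{2,6-dimethoxy-4-[(E)-prop-1-enyl]phenoxy}propan-1-ol A2 as a racemic erythro/threo mixture.
- For it: the whole skeleton, ring B and the propenyl group appear in one step from the commercial phenol A1. Both ortho positions are blocked, so 8-5' coupling cannot occur. Methylation of the ring A phenol of alcohol A2 can use ordinary base because the ketone does not yet exist. Oxidation of the C7 carbinol would then finish the synthesis in about three steps.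
- Against it: C8 is formed from a planar radical, so A2 is racemic; both diastereomers converge on racemic ketone, and the single enantiomer would need a resolution that discards half the material. Coupling through 8-8' and further oxidation of the product also compete.
- Comparison: on step count this alternative is clearly stronger. The chosen strategy offers an absolute configuration fixed by construction from ester 1 and a union that is not statistical.

**Alternative 2:** The C8–C9 bond is disconnected. Forward, the sodium enolate of (R)-4-benzyl-3-{[2,6-dimethoxy-4-((E)-prop-1-enyl)phenoxy]acetyl}oxazolidin-2-one A3, formed with a strong amide base at low temperature, is methylated on the face away from the benzyl group. This gives (R)-4-benzyl-3-{(S)-2-[2,6-dimethoxy-4-((E)-prop-1-enyl)phenoxy]propanoyl}oxazolidin-2-one A4.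
- For it: the facial selectivity of the chelated enolate of imide A3 is dependable, the diastereomers of imide A4 can be separated to raise purity, and ring B is used as an intact phenol, so no aromatisation is needed. On predictability of the ether bond and of ring B it is stronger than the chosen strategy.
- Against it: a stereocentre that can be bought in ester 1 is made here with a stoichiometric auxiliary and strongly basic enolate chemistry. After the key step the hindered imide A4 must still be cleaved and converted into the aryl ketone by way of an amide and the aryl Grignard reagent 6, so the sequence is linear and of about the same length.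
- Comparison: similar step count, higher confidence in each step. The chosen strategy offers convergence, a chiral-pool stereocentre and no auxiliary to attach and remove.

**Alternative 3:** The C7–C8 bond is disconnected. Forward, racemic 2-(4-allyl-2,6-dimethoxyphenoxy)propanoic acid A5 and 3,4,5-trimethoxybenzoyl chloride A6 are coupled under visible light by an iridium photocatalyst together with a chiral nickel bis(oxazoline) catalyst, with decarboxylation. This gives (S)-2-(4-allyl-2,6-dimethoxyphenoxy)-1-(3,4,5-trimethoxyphenyl)propan-1-one A7.
- For it: it is the most convergent plan, the racemic acid A5 suffices, the ketone is formed directly from acid chloride A6 under non-basic conditions, and the count is about four steps; on step economy it beats the chosen route.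
- Against it: the enantioselectivity must come from the catalyst acting on a radical that carries a bulky, doubly ortho-substituted aryloxy group, and ketone A7 offers no diastereomer or crystalline handle to upgrade it. The propenyl group must be carried as allyl, because a styrene would not survive the excited photocatalyst and the radical intermediates, and the final allyl-to-propenyl shift in A7 must then be done without base because of C8.
- Comparison: shorter, but the configuration depends on an untested catalyst–substrate match. The chosen strategy takes the configuration from ester 1 and carries the (E)-propenyl group from the first step.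

Key step: step 7

Remark on the chemistry: 16 is drawn as the diketone; it should exist mainly as its enol (a 2-alkoxy-3-hydroxycyclohex-2-enone) and as a mixture of isomers at the ring carbons. All of these give the same arene 17, so the mixture is carried on as such.

## Route

Step 1
Reactants: 1 ethyl (S)-lactate; 2 morpholine
Product: 3 (2S)-2-hydroxy-1-(morpholin-4-yl)propan-1-one
Conditions: 2 (1.5 equiv), neat, 85 °C, EtOH distilled off
Reagents that add atoms: none
Why: Direct aminolysis of an alpha-hydroxy ester by a secondary amine (ester-to-amide exchange), helped by hydrogen bonding from the neighbouring hydroxyl; no bond to the stereocentre is touched, so (S) is carried over.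

Step 2
Reactants: 3 (2S)-2-hydroxy-1-(morpholin-4-yl)propan-1-one
Product: 4 (2S)-2-[(tert-butyldimethylsilyl)oxy]-1-(morpholin-4-yl)propan-1-one
Conditions: TBSCl, imidazole, DMF, 0 °C to rt
Reagents that add atoms: tert-butyldimethylsilyl chloride, CC(C)(C)[Si](C)(C)Cl
Why: Imidazole-promoted silylation of a secondary alcohol; it removes the acidic O–H before the organometallic step and does not involve the stereocentre.

Step 3
Reactants: 5 5-bromo-1,2,3-trimethoxybenzene; 4 (2S)-2-[(tert-butyldimethylsilyl)oxy]-1-(morpholin-4-yl)propan-1-one
Product: 7 (2S)-2-[(tert-butyldimethylsilyl)oxy]-1-(3,4,5-trimethoxyphenyl)propan-1-one, via arylmagnesium bromide 6 (not isolated)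
Conditions: 5, Mg, THF, 40 °C; then 4, THF, 0 °C; aq. NH4Cl
Reagents that add atoms: none
Why: Grignard formation followed by acyl substitution on a morpholine amide, which like an N-methoxy-N-methyl amide holds the magnesium-bound tetrahedral adduct until the quench, so the ketone appears only on work-up and is not attacked a second time; the amide alpha-hydrogen is only weakly acidic and addition at 0 °C is fast, so C8 should stay (S).

Step 4
Reactants: 7 (2S)-2-[(tert-butyldimethylsilyl)oxy]-1-(3,4,5-trimethoxyphenyl)propan-1-one
Product: 8 (2S)-2-hydroxy-1-(3,4,5-trimethoxyphenyl)propan-1-one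
Conditions: aq. HF (48%), MeCN, 0 °C to rt
Reagents that add atoms: none
Why: Acidic fluoride cleavage of a silyl ether; a basic fluoride source is avoided because the alpha-hydroxy aryl ketone would enolise (racemisation, alpha-ketol shift), whereas dilute HF at or below room temperature should leave C8 untouched.

Step 5
Reactants: 9 (3E,5E)-hepta-3,5-dien-2-one; 10 dimethyl malonate
Product: 14 5-[(1E)-prop-1-en-1-yl]cyclohexane-1,3-dione, via Michael adduct 11 (not isolated), via cyclic keto ester 12 (not isolated), via keto acid 13 (not isolated)
Conditions: NaOMe, MeOH, reflux; then aq. NaOH, reflux; then aq. HCl to pH 1, 70 °C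
Reagents that add atoms: none
Why: Michael addition, Claisen (Dieckmann-type) ring closure, saponification and decarboxylation, the classical dihydroresorcinol synthesis; the malonate anion adds at C4 of 9 and the methyl ketone enolate closes the six-membered ring, while an adduct formed at C6 cannot ring-close (it would need an eight-membered ring) and reverts under the equilibrating alkoxide conditions, so material should drain into the stabilised enolate of 12 with the (E) alkene unchanged.

Step 6
Reactants: 14 5-[(1E)-prop-1-en-1-yl]cyclohexane-1,3-dione
Product: 15 2-diazo-5-[(1E)-prop-1-en-1-yl]cyclohexane-1,3-dione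
Conditions: 4-acetamidobenzenesulfonyl azide, Et3N, MeCN, 0 °C to rt
Reagents that add atoms: 4-acetamidobenzenesulfonyl azide, CC(=O)Nc1ccc(cc1)S(=O)(=O)N=[N+]=[N-]
Why: Regitz diazo transfer to the acidic methylene of a 1,3-dione (enolate attack on the terminal azide nitrogen, then fragmentation of the triazene); the alkene and carbon 5 are spectators.

Step 7
Reactants: 8 (2S)-2-hydroxy-1-(3,4,5-trimethoxyphenyl)propan-1-one; 15 2-diazo-5-[(1E)-prop-1-en-1-yl]cyclohexane-1,3-dione
Product: 16 2-{[(2S)-1-oxo-1-(3,4,5-trimethoxyphenyl)propan-2-yl]oxy}-5-[(1E)-prop-1-en-1-yl]cyclohexane-1,3-dione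
Conditions: Rh2(OAc)4 (2 mol %), 4 Å MS, PhF, 70 °C, slow addition of 15 (1.5 equiv)
Reagents that add atoms: none
Why: Rh2(OAc)4 takes up the diazo carbon of 15, the diazo nitrogen leaves, and the resulting dirhodium carbenoid, flanked by two carbonyl groups, is strongly electrophilic at carbon 2 of the dione (the future C4'). The hydroxyl oxygen of 8 adds to it to give a metal-bound oxonium ylide, and a 1,2-proton shift releases the 2-alkoxy-1,3-dione 16 and the catalyst; this forms the O–C4' bond and nothing else. The closest known reaction type is the Rh2(OAc)4-catalysed O–H insertion of 2-diazo-1,3-dicarbonyl compounds, 2-diazocyclohexane-1,3-diones included, into primary and secondary alcohols. No ring is closed. The only new stereogenic element is carbon 2 of the dione ring, which enolises freely and disappears on aromatisation, so it needs no control; C8 keeps its (S) configuration because none of its bonds is broken and the medium is neutral and aprotic. The step needs chemoselectivity for O–H insertion: the carbenoid has no hydrogen on its neighbouring carbons to shift and cannot reach its own propenyl group across the ring, an acceptor/acceptor carbenoid cyclopropanates an unactivated 1,2-disubstituted alkene only slowly, the conjugated ketone oxygen of 8 is a poorer donor than the hydroxyl beside it, ring A is deactivated by its acyl group, and Wolff rearrangement needs more forcing conditions. Slow addition of 15 to a concentrated, dry solution of 8 keeps the carbenoid concentration low and favours trapping by the alcohol over trapping by traces of moisture or by the enol of 16.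

Step 8
Reactants: 16 2-{[(2S)-1-oxo-1-(3,4,5-trimethoxyphenyl)propan-2-yl]oxy}-5-[(1E)-prop-1-en-1-yl]cyclohexane-1,3-dione
Product: 17 (2S)-2-{2,6-dihydroxy-4-[(1E)-prop-1-en-1-yl]phenoxy}-1-(3,4,5-trimethoxyphenyl)propan-1-one
Conditions: DDQ (1.05 equiv), dry 1,4-dioxane, rt to 60 °C
Reagents that add atoms: none
Why: Quinone dehydrogenation of an enolisable cyclohexane-1,3-dione to a dihydroxyarene: DDQ abstracts hydride from carbon 5 of the bis-enol, the one ring C–H that is allylic both to the dienol and to the propenyl group, which gives the ring-protonated form of 17 (an arenium ion) that aromatises by loss of a proton. The medium is not basic, so C8 is untouched, and one equivalent of oxidant in dry solvent should limit attack on the new propenylarene, whose para oxygen is twisted out of conjugation by its two ortho neighbours.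

Step 9
Reactants: 17 (2S)-2-{2,6-dihydroxy-4-[(1E)-prop-1-en-1-yl]phenoxy}-1-(3,4,5-trimethoxyphenyl)propan-1-one
Product: 18 (2S)-2-{2,6-dimethoxy-4-[(1E)-prop-1-en-1-yl]phenoxy}-1-(3,4,5-trimethoxyphenyl)propan-1-one
Conditions: TMSCHN2 (excess), iPr2NEt (1 equiv), MeCN/MeOH, 0 °C to rt; AcOH quench
Reagents that add atoms: trimethylsilyldiazomethane, C[Si](C)(C)C=[N+]=[N-]
Why: O-Methylation of phenols by a diazoalkane (proton transfer to the diazo carbon, desilylation by methanol, SN2 attack of the phenoxide on the methyldiazonium ion); no strong base or hard alkylating agent meets the C8–H, the hindered amine is far too weak to enolise C7/C8 at a useful rate, and an aryl ketone does not react with the diazoalkane without a Lewis acid.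

## Compound list

1 | ethyl (S)-lactate | C[C@H](O)C(=O)OCC | starting material
2 | morpholine | C1COCCN1 | starting material
3 | (2S)-2-hydroxy-1-(morpholin-4-yl)propan-1-one | C[C@H](O)C(=O)N1CCOCC1 | intermediate
4 | (2S)-2-[(tert-butyldimethylsilyl)oxy]-1-(morpholin-4-yl)propan-1-one | C[C@H](O[Si](C)(C)C(C)(C)C)C(=O)N1CCOCC1 | intermediate
5 | 5-bromo-1,2,3-trimethoxybenzene | COc1cc(Br)cc(OC)c1OC | starting material
6 | (3,4,5-trimethoxyphenyl)magnesium bromide | COc1cc([Mg]Br)cc(OC)c1OC | intermediate
7 | (2S)-2-[(tert-butyldimethylsilyl)oxy]-1-(3,4,5-trimethoxyphenyl)propan-1-one | C[C@H](O[Si](C)(C)C(C)(C)C)C(=O)c1cc(OC)c(OC)c(OC)c1 | intermediate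
8 | (2S)-2-hydroxy-1-(3,4,5-trimethoxyphenyl)propan-1-one | C[C@H](O)C(=O)c1cc(OC)c(OC)c(OC)c1 | intermediate
9 | (3E,5E)-hepta-3,5-dien-2-one | C/C=C/C=C/C(C)=O | starting material
10 | dimethyl malonate | COC(=O)CC(=O)OC | starting material
11 | dimethyl 2-[(2E)-6-oxohept-2-en-4-yl]propanedioate (racemic) | C/C=C/C(CC(C)=O)C(C(=O)OC)C(=O)OC | intermediate
12 | methyl 2,4-dioxo-6-[(1E)-prop-1-en-1-yl]cyclohexane-1-carboxylate (present as its sodium enolate) | COC(=O)C1C(=O)CC(=O)CC1/C=C/C | intermediate
13 | 2,4-dioxo-6-[(1E)-prop-1-en-1-yl]cyclohexane-1-carboxylic acid | OC(=O)C1C(=O)CC(=O)CC1/C=C/C | intermediate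
14 | 5-[(1E)-prop-1-en-1-yl]cyclohexane-1,3-dione | C/C=C/C1CC(=O)CC(=O)C1 | intermediate
15 | 2-diazo-5-[(1E)-prop-1-en-1-yl]cyclohexane-1,3-dione | C/C=C/C1CC(=O)C(=[N+]=[N-])C(=O)C1 | intermediate
16 | 2-{[(2S)-1-oxo-1-(3,4,5-trimethoxyphenyl)propan-2-yl]oxy}-5-[(1E)-prop-1-en-1-yl]cyclohexane-1,3-dione | C/C=C/C1CC(=O)C(O[C@@H](C)C(=O)c2cc(OC)c(OC)c(OC)c2)C(=O)C1 | intermediate
17 | (2S)-2-{2,6-dihydroxy-4-[(1E)-prop-1-en-1-yl]phenoxy}-1-(3,4,5-trimethoxyphenyl)propan-1-one | C/C=C/c1cc(O)c(O[C@@H](C)C(=O)c2cc(OC)c(OC)c(OC)c2)c(O)c1 | intermediate
18 | (2S)-2-{2,6-dimethoxy-4-[(1E)-prop-1-en-1-yl]phenoxy}-1-(3,4,5-trimethoxyphenyl)propan-1-one | C/C=C/c1cc(OC)c(O[C@@H](C)C(=O)c2cc(OC)c(OC)c(OC)c2)c(OC)c1 | target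

## Step count and least certain steps

Total step count: 9. Longest linear sequence: 7 steps (steps 1, 2, 3, 4, 7, 8, 9); the diazo fragment takes 2 steps (5, 6) before the union.

**Step 7 (key step).**
- What may go wrong: trapping of the carbenoid by something other than the hydroxyl of 8. The candidates are the ketone oxygen of 8 (carbonyl ylide formation and ring closure onto the dione oxygen), traces of moisture, the enol O–H of product 16 (a second insertion), or the alkene of another molecule. The cause is that a secondary alcohol next to a ketone is hindered and only moderately nucleophilic.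
- Fallback: make the ether by a Mitsunobu reaction with inversion, with ring B aromatic from the start. Commercial methyl (R)-lactate F1 and (E)-2,6-dimethoxy-4-(prop-1-enyl)phenol F2 are coupled with PPh3 and diisopropyl azodicarboxylate in THF at 0 °C. SN2 displacement of the oxyphosphonium group by the phenoxide inverts the carbinol carbon and should give methyl (2S)-2-{2,6-dimethoxy-4-[(1E)-prop-1-en-1-yl]phenoxy}propanoate F3. Ester F3 is converted with N,O-dimethylhydroxylamine hydrochloride and iPrMgCl in THF at −20 °C into (2S)-2-{2,6-dimethoxy-4-[(1E)-prop-1-en-1-yl]phenoxy}-N-methoxy-N-methylpropanamide F4. Amide F4 is then treated at 0 °C with the Grignard reagent 6, made from 5 as in step 3, which gives 18 on aqueous quench. The fallback sets out from 5 and comes back to the route at 18; it replaces the key step and steps 8 and 9, at the price of the less common (R)-lactate.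

**Step 8.**
- What may go wrong: carbon–carbon or carbon–oxygen bond formation between the nucleophilic enol of 16 and the quinone instead of hydride transfer; continued oxidation of the newly formed propenylarene at its allylic methyl group; acid-promoted dehydration of the hemiketal that the enol hydroxyl can form with the C7 ketone, which would destroy C8.
- Fallback: methylate first and dehydrogenate by a different mechanism. Compound 16 is treated with TMSCHN2 in toluene/MeOH without added base; the acidic enol is methylated, giving 3-methoxy-2-{[(2S)-1-oxo-1-(3,4,5-trimethoxyphenyl)propan-2-yl]oxy}-5-[(1E)-prop-1-en-1-yl]cyclohex-2-en-1-one F5 as a mixture of ring isomers. F5 no longer has a nucleophilic enol or a free hydroxyl. It is dehydrogenated with catalytic Pd(OCOCF3)2 in DMSO under O2 at 80 °C; a divalent palladium enolate forms and undergoes beta-hydride elimination, with O2 as the terminal oxidant. This gives (2S)-2-{2-hydroxy-6-methoxy-4-[(1E)-prop-1-en-1-yl]phenoxy}-1-(3,4,5-trimethoxyphenyl)propan-1-one F6. The palladium hydride formed could move the alkene before the ring is aromatic, so the reaction would be stopped early. F6 is methylated under the conditions of step 9 to give 18. The fallback sets out from 16 and comes back at 18.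

**Step 9.**
- What may go wrong: incomplete methylation of the second phenol, which is hindered and hydrogen-bonded to the neighbouring ether oxygen; or slow epimerisation at C8 if more amine or longer times are used to force conversion.
- Fallback: Mitsunobu methylation of 17 with MeOH, PPh3 and diisopropyl azodicarboxylate in THF at rt. The alcohol is activated and the phenol is not exposed to an amine base, so neither amine nor diazoalkane is involved. It sets out from 17 and ends at 18 and makes no new compound.

**Step 4.**
- What may go wrong: partial racemisation of C8 or an alpha-ketol shift through acid-catalysed enolisation while the silyl ether is being cleaved.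
- Fallback: leave out the protecting group. The unprotected amide 3 is treated in THF at 0 °C with an excess (about 2.5 equiv) of the Grignard reagent 6; the first equivalent forms the magnesium alkoxide, which protects the hydroxyl and chelates the tetrahedral adduct, and mild aqueous NH4Cl quench gives 8 directly. It sets out from 3 and 6, comes back at 8, replaces steps 2 to 4 and makes no new compound.

## Further compounds

F1 | step 7 | methyl (R)-lactate | C[C@@H](O)C(=O)OC
F2 | step 7 | (E)-2,6-dimethoxy-4-(prop-1-enyl)phenol | C/C=C/c1cc(OC)c(O)c(OC)c1
F3 | step 7 | methyl (2S)-2-{2,6-dimethoxy-4-[(1E)-prop-1-en-1-yl]phenoxy}propanoate | C/C=C/c1cc(OC)c(O[C@@H](C)C(=O)OC)c(OC)c1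
F4 | step 7 | (2S)-2-{2,6-dimethoxy-4-[(1E)-prop-1-en-1-yl]phenoxy}-N-methoxy-N-methylpropanamide | C/C=C/c1cc(OC)c(O[C@@H](C)C(=O)N(C)OC)c(OC)c1
F5 | step 8 | 3-methoxy-2-{[(2S)-1-oxo-1-(3,4,5-trimethoxyphenyl)propan-2-yl]oxy}-5-[(1E)-prop-1-en-1-yl]cyclohex-2-en-1-one | C/C=C/C1CC(=O)C(O[C@@H](C)C(=O)c2cc(OC)c(OC)c(OC)c2)=C(OC)C1
F6 | step 8 | (2S)-2-{2-hydroxy-6-methoxy-4-[(1E)-prop-1-en-1-yl]phenoxy}-1-(3,4,5-trimethoxyphenyl)propan-1-one | C/C=C/c1cc(O)c(O[C@@H](C)C(=O)c2cc(OC)c(OC)c(OC)c2)c(OC)c1
F0 | step 9 | none | none
F0 | step 4 | none | none
A1 | alternative 1 | (E)-2,6-dimethoxy-4-(prop-1-enyl)phenol | C/C=C/c1cc(OC)c(O)c(OC)c1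
A2 | alternative 1 | 1-(4-hydroxy-3,5-dimethoxyphenyl)-2-{2,6-dimethoxy-4-[(E)-prop-1-enyl]phenoxy}propan-1-ol (racemic, erythro and threo) | C/C=C/c1cc(OC)c(OC(C)C(O)c2cc(OC)c(O)c(OC)c2)c(OC)c1
A3 | alternative 2 | (R)-4-benzyl-3-{[2,6-dimethoxy-4-((E)-prop-1-enyl)phenoxy]acetyl}oxazolidin-2-one | C/C=C/c1cc(OC)c(OCC(=O)N2[C@H](Cc3ccccc3)COC2=O)c(OC)c1
A4 | alternative 2 | (R)-4-benzyl-3-{(S)-2-[2,6-dimethoxy-4-((E)-prop-1-enyl)phenoxy]propanoyl}oxazolidin-2-one | C/C=C/c1cc(OC)c(O[C@@H](C)C(=O)N2[C@H](Cc3ccccc3)COC2=O)c(OC)c1
A5 | alternative 3 | 2-(4-allyl-2,6-dimethoxyphenoxy)propanoic acid (racemic) | C=CCc1cc(OC)c(OC(C)C(=O)O)c(OC)c1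
A6 | alternative 3 | 3,4,5-trimethoxybenzoyl chloride | COc1cc(C(=O)Cl)cc(OC)c1OC
A7 | alternative 3 | (S)-2-(4-allyl-2,6-dimethoxyphenoxy)-1-(3,4,5-trimethoxyphenyl)propan-1-one | C=CCc1cc(OC)c(O[C@@H](C)C(=O)c2cc(OC)c(OC)c(OC)c2)c(OC)c1
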